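**Retrosynthetic overview** (labdane numbering)
1. C17–OH comes from a last-step allylic C–H oxidation of the C8 methyl group of the Δ7-labdene acid. The acid and the acetate stay unprotected.
2. The decalin is cut at C4–C5 and C9–C10 together. Both bonds form in one catalytic asymmetric, proton-initiated, elimination-terminated cycloisomerisation of the complete acyclic C22 acetoxy acid. Ring A closes first and ring B follows in the same cationic event, which sets C5, C9 and C10.
3. The Z-(acetoxymethyl)enoate comes from a C13–C16 cross-coupling on a Z-enol triflate.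
4. C11–C12 comes from (E,E)-farnesyl bromide and the tert-butyl acetoacetate dianion, with the resulting enolate triflated in the same flask.

Assumption: (2E,6E)-farnesyl bromide, (tributylstannyl)methanol and LDA solution are bought, and the chiral IDPi acid (either enantiomer, from (R)- or (S)-BINOL) counts as an available catalyst whose preparation is not counted.

**Step 1**
Reactants: 1 tert-butyl acetoacetate; 2 (2E,6E)-farnesyl bromide
Product: 5 tert-butyl (2Z,6E,10E)-7,11,15-trimethyl-3-(trifluoromethylsulfonyloxy)hexadeca-2,6,10,14-tetraenoate, via dilithio dianion 3 (not isolated), via lithium Z-enolate 4 (not isolated)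
Conditions: LDA (2.05 equiv), THF, 0 °C; 2 (0.9 equiv), 0 °C, 1 h; PhNTf2 (1.3 equiv), 0 °C to rt; aq NH4Cl
Reagents that add atoms: N-phenylbis(trifluoromethanesulfonimide), O=S(=O)(N(c1ccccc1)S(=O)(=O)C(F)(F)F)C(F)(F)F
Why: Huckin–Weiler γ-alkylation of the acetoacetate dianion (SN2 at the primary allylic bromide, E,E geometry untouched) leaves the lithium-chelated U-shaped enolate, and its O-sulfonylation fixes OTf cis to the ester (Z); no stereocentre is formed.

**Step 2**
Reactants: 5 Z-enol triflate; 6 (tributylstannyl)methanol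
Product: 8 tert-butyl (2Z,6E,10E)-3-(acetoxymethyl)-7,11,15-trimethylhexadeca-2,6,10,14-tetraenoate, via hydroxymethyl ester 7 (not isolated)
Conditions: Pd2(dba)3 (2.5 mol %), AsPh3 (20 mol %), LiCl (3 equiv), NMP, 45 °C; then air, 0 °C, Ac2O, pyridine, DMAP (cat.)
Reagents that add atoms: acetic anhydride, CC(=O)OC(C)=O
Why: Stille coupling (hydroxymethyl transfer from tin) goes with retention at the vinyl carbon, so CH2OH ends cis to the ester, and the bulky tert-butyl ester delays lactonisation long enough for DMAP-catalysed acetylation in the same flask.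

**Step 3**
Reactants: 8 acetoxy tert-butyl ester
Product: 10 (2Z,6E,10E)-3-(acetoxymethyl)-7,11,15-trimethylhexadeca-2,6,10,14-tetraenoic acid, via trimethylsilyl ester 9 (not isolated)
Conditions: TMSOTf (2.5 equiv), 2,6-lutidine (4 equiv), CH2Cl2, 0 °C to rt; pH 4 citrate work-up
Reagents that add atoms: none
Why: Silyl-triflate-mediated tert-butyl ester cleavage (loss of the tert-butyl cation as isobutene, buffered by lutidine) is non-protic, so the three trisubstituted alkenes, the Z-enoate and the primary acetate survive, and the silyl ester hydrolyses on work-up.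

**Step 4**
Reactants: 10 acyclic acetoxy acid
Product: 11 ent-16-acetoxylabda-7,13Z-dien-15-oic acid, (5R,9R,10R), trans-decalin with H-5 and H-9 on the face opposite CH3-20 and the C9 chain equatorial
Conditions: confined chiral imidodiphosphorimidate (IDPi) Brønsted acid (5 mol %, the enantiomer that furnishes 11), perfluoro-tert-butanol (0.05 M), −10 °C, 48–72 h; silica plug
Reagents that add atoms: none
Why: Proposed new method: the confined acid protonates only the exposed terminal isopropylidene of 10 folded chair–chair in its pocket; C5 then attacks C4 and C9 attacks C10 by anti addition across both E-alkenes (Stork–Eschenmoser), which makes H-5/CH3-20 trans and the C9 chain equatorial, while the catalyst enantiomer fixes the absolute sense; the electron-poor C13=C14 cannot join in, and neither O-function can reach C8 (only 8- or 9-membered closures), so the tertiary C8 cation ends by loss of axial H-7 to the IDPi anion (the kinetic α-ionone/drimenol-type E1 outcome), and any more accessible Δ8(17) isomer is re-protonated and funnelled to Δ7; the closest known reaction types are the IDPi-catalysed asymmetric head-to-tail polyene cyclisation of homofarnesol and homofarnesylic acid in fluorinated alcohols (O-terminated, free CO2H tolerated) and IDPi-catalysed cationic rearrangements of alkenes that finish by regioselective deprotonation.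

**Step 5**
Reactants: 11 bicyclic acetoxy acid
Product: 12 ent-16-acetoxy-17-hydroxylabda-7,13Z-dien-15-oic acid, (5R,9S,10R) (CNP0276022.2)
Conditions: SeO2 (0.3 equiv), t-BuOOH (5.5 M in decane, 2.5 equiv), CH2Cl2, 0 °C to rt, stopped before enal builds up
Reagents that add atoms: tert-butyl hydroperoxide, CC(C)(C)OO (terminal O source); selenium dioxide, O=[Se]=O (O carrier)
Why: In this Riley oxidation (Sharpless–Umbreit catalytic variant), the ene reaction puts Se on C7 and takes H from the substituents of the more substituted terminus C8, where CH3 beats the hindered tertiary C9–H; the [2,3]-shift then returns the Δ7 alkene with O on C17, the electron-poor C13=C14 is inert, and no stereocentre is touched (the C9 descriptor changes from R to S only because of CIP priorities).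

**Compound list**
1 | tert-butyl acetoacetate | CC(=O)CC(=O)OC(C)(C)C | starting material
2 | (2E,6E)-farnesyl bromide | CC(C)=CCC/C(C)=C/CC/C(C)=C/CBr | starting material
3 | dilithio dianion of tert-butyl acetoacetate | [Li+].[Li+].[CH2-]C(=O)[CH-]C(=O)OC(C)(C)C | intermediate
4 | lithium (Z)-enolate of tert-butyl (6E,10E)-7,11,15-trimethyl-3-oxohexadeca-6,10,14-trienoate | [Li+].CC(C)=CCC/C(C)=C/CC/C(C)=C/CC/C([O-])=C/C(=O)OC(C)(C)C | intermediate
5 | tert-butyl (2Z,6E,10E)-7,11,15-trimethyl-3-(trifluoromethylsulfonyloxy)hexadeca-2,6,10,14-tetraenoate | CC(C)=CCC/C(C)=C/CC/C(C)=C/CC/C(OS(=O)(=O)C(F)(F)F)=C/C(=O)OC(C)(C)C | intermediate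
6 | (tributylstannyl)methanol | CCCC[Sn](CCCC)(CCCC)CO | starting material
7 | tert-butyl (2Z,6E,10E)-3-(hydroxymethyl)-7,11,15-trimethylhexadeca-2,6,10,14-tetraenoate | CC(C)=CCC/C(C)=C/CC/C(C)=C/CC/C(CO)=C/C(=O)OC(C)(C)C | intermediate
8 | tert-butyl (2Z,6E,10E)-3-(acetoxymethyl)-7,11,15-trimethylhexadeca-2,6,10,14-tetraenoate | CC(C)=CCC/C(C)=C/CC/C(C)=C/CC/C(COC(C)=O)=C/C(=O)OC(C)(C)C | intermediate
9 | trimethylsilyl (2Z,6E,10E)-3-(acetoxymethyl)-7,11,15-trimethylhexadeca-2,6,10,14-tetraenoate | CC(C)=CCC/C(C)=C/CC/C(C)=C/CC/C(COC(C)=O)=C/C(=O)O[Si](C)(C)C | intermediate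
10 | (2Z,6E,10E)-3-(acetoxymethyl)-7,11,15-trimethylhexadeca-2,6,10,14-tetraenoic acid | CC(C)=CCC/C(C)=C/CC/C(C)=C/CC/C(COC(C)=O)=C/C(=O)O | intermediate
11 | (2Z)-3-(acetoxymethyl)-5-[(1R,4aR,8aR)-2,5,5,8a-tetramethyl-1,4,4a,5,6,7,8,8a-octahydronaphthalen-1-yl]pent-2-enoic acid | CC(=O)OC/C(=C\C(=O)O)CC[C@@H]1C(C)=CC[C@@H]2C(C)(C)CCC[C@@]12C | intermediate
12 | (2Z)-3-(acetoxymethyl)-5-[(1S,4aR,8aR)-2-(hydroxymethyl)-5,5,8a-trimethyl-1,4,4a,5,6,7,8,8a-octahydronaphthalen-1-yl]pent-2-enoic acid | CC(=O)OC/C(=C\C(=O)O)CC[C@@H]1C(CO)=CC[C@@H]2C(C)(C)CCC[C@@]12C | target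

**Total step count:** 5. **Longest linear sequence:** 5 (2 → 5 → 8 → 10 → 11 → 12).

**Steps most likely to fail**

**Step 4.**
- Risks: no O-nucleophile anchors the chain at C8, so ee may be modest. Δ8(9) or Δ8(17) isomers, monocyclic products, or slow acid-catalysed loss of AcOH to the butenolide may also appear.
- Fallback: it sets out from 10 and comes back at 11, and it gives up catalyst control.
- 10 is cyclised with fluorosulfonic acid in 2-nitropropane at −78 °C. This low-temperature superacid cyclisation ends by loss of H-7 for farnesyl-type substrates, and the O-protonated acetoxymethyl and carboxyl groups keep C13=C14 out of the cascade. The product is the racemic trans-fused bicyclic acid F1.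
- F1 is resolved classically by crystallisation with whichever antipode of 1-phenylethylamine gives the less soluble salt of the wanted acid. This gives the diastereomerically pure ammonium salt F2.
- Cold dilute citric acid liberates 11 from F2.

**Step 5.**
- Risks: over-oxidation to the enal, competing oxidation at C6, and moderate conversion.
- Fallback: it sets out from 11 and comes back at 12, and it replaces C–H oxidation by epoxide chemistry.
- mCPBA/NaHCO3 in CH2Cl2 at 0 °C attacks only the electron-rich Δ7 alkene, from the face opposite CH3-20. This gives the 7,8-epoxide F3.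
- TMSOTf/DBU in toluene, −78 °C to rt, isomerises the epoxide to an allyl silyl ether: C8–O ionises and the unhindered C17–H is removed. This gives the bis-silylated 7-silyloxy-8(17)-ene F4.
- pH 4 work-up gives the 7-hydroxy-8(17)-ene F5.
- Ph3SiOReO3 (2 mol %) in Et2O at 0 °C catalyses the 1,3-transposition of the allylic alcohol. Oxygen moves from C7 to C17, towards the primary alcohol and the trisubstituted alkene, which is 12.

**Step 2.**
- Risks: slow sp3 transfer from tin, and lactonisation of 7 to the butenolide before acetylation.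
- Fallback: it sets out from 5 and comes back at 7, and it brings in C16 as CO.
- Pd(PPh3)4, LiCl, CO (1 atm) and slow addition of Bu3SnH in THF at 50 °C (reductive carbonylation of a vinyl triflate) give the Z-formyl enoate F6. F6 cannot lactonise and can be purified.
- NaBH4/CeCl3 in MeOH at −78 °C (Luche reduction) gives 7 in the cold. It is acetylated at once as in step 2 to give 8.

**Further compounds**
F1 | step 4 | racemic 16-acetoxylabda-7,13Z-dien-15-oic acid (rac-11) | CC(=O)OC/C(=C\C(=O)O)CC[C@@H]1C(C)=CC[C@@H]2C(C)(C)CCC[C@@]12C.CC(=O)OC/C(=C\C(=O)O)CC[C@H]1C(C)=CC[C@H]2C(C)(C)CCC[C@]12C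
F2 | step 4 | 1-phenylethylammonium salt of 11 (the amine, a single enantiomer, is drawn without its configuration) | CC(=O)OC/C(=C\C(=O)[O-])CC[C@@H]1C(C)=CC[C@@H]2C(C)(C)CCC[C@@]12C.CC([NH3+])c1ccccc1
F3 | step 5 | 7,8-epoxide of 11, oxygen on the face opposite CH3-20 | CC(=O)OC/C(=C\C(=O)O)CC[C@@H]1[C@@]3(C)O[C@H]3C[C@@H]2C(C)(C)CCC[C@@]12C
F4 | step 5 | trimethylsilyl ent-16-acetoxy-7-(trimethylsilyloxy)labda-8(17),13Z-dien-15-oate | CC(=O)OC/C(=C\C(=O)O[Si](C)(C)C)CC[C@@H]1C(=C)[C@@H](O[Si](C)(C)C)C[C@@H]2C(C)(C)CCC[C@@]12C
F5 | step 5 | ent-16-acetoxy-7-hydroxylabda-8(17),13Z-dien-15-oic acid, OH on the face opposite CH3-20 | CC(=O)OC/C(=C\C(=O)O)CC[C@@H]1C(=C)[C@@H](O)C[C@@H]2C(C)(C)CCC[C@@]12C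
F6 | step 2 | tert-butyl (2Z,6E,10E)-3-formyl-7,11,15-trimethylhexadeca-2,6,10,14-tetraenoate | CC(C)=CCC/C(C)=C/CC/C(C)=C/CC/C(C=O)=C/C(=O)OC(C)(C)C
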